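## Analysis of the target

The target joins two small units through a benzylic ester and contains one ring system, a 2,3-dihydro-1-benzofuran (ring atoms O1, C2, C3, C3a–C7a). The ring carries an isopropenyl group at ring C2 and an acyloxymethyl group at C5. The acyl part is a four-carbon diacid chain (C1–C4): C1 is a free carboxyl, C2 carries a hexylidene group (alkene C2=C1′), C3 carries a methyl group, and C4 is the ester carbonyl.

There are two stereocentres, ring C2 (S) and chain C3 (R). They are eight bonds apart and cannot influence each other, so each must be set by a reagent or catalyst. The third stereo element is the C2=C1′ geometry, read from the SMILES as 2Z: the pentyl chain is cis to the free C1 carboxyl and the vinylic hydrogen on C1′ is cis to C3. This is the pattern left by syn addition of hydrogen and a carbon group across the triple bond of a 2-ynoate; a base-mediated condensation would favour the other isomer.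

Chain C3 is the hub and the weak point. It is α to the C4 ester carbonyl and allylic to C2=C1′, so base can epimerise it or move the double bond into the C2–C3 position, giving the achiral 2-hexyl-3-methylbutenedioate. Other sensitive groups are the p-alkoxybenzyl-type ester (acid, hydrogenolysis), the isopropenyl group on an allylic aryl ether carbon (acid, hydrogenation, radicals) and the Z-enoic acid.

The difficulty is to differentiate the two carboxyls, to create C3 next to an alkene of the less favoured geometry, and never to expose C3 afterwards to base or to activation of C4.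

## Retrosynthetic reasoning

**C1 carboxyl (12 ⇐ 10 via 11).** The free acid is unmasked last. The mask must survive a nickel hydride and a mild base and must leave without acid, hydrogen or strong base. A 2-silylethyl ester, cleaved by fluoride, meets this. The carboxylate salt 11 is protonated in the same flask.

**C2–C3 bond (10 ⇐ 6 + 9), the key disconnection.** The bond between the stereocentre and the alkene carbon is cut. This is preferred over cutting C2=C1′ or the ester C–O bond because it turns both difficult features into consequences of one bond formation:
- C3 becomes the carbon of a racemic α-bromo ester (6), whose configuration need not be controlled.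
- C2 becomes the α-carbon of the 2-ynoate 9, and C1′ receives a hydrogen.
- The forward reaction must add H to C1′ and C3 to C2 on the same face of the triple bond (this gives 2Z), with nickel at the ester-bearing carbon, and must convert both C–Br epimers into 3R.
- The benzylic ester is already in place in 6, so C4 is never activated once C3 exists.

**Benzylic ester C–O (6 ⇐ 4 + 5).** The ester is made before the stereocentre, by a carbodiimide esterification of alcohol 4 with racemic acid 5. Nothing stereochemical is at stake at this stage.

**Silylethyl ester (9 ⇐ 7 + 8).** A plain esterification of the commercial ynoic acid 7 with alcohol 8.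

**Dihydrofuran ring (4 ⇐ 3 ⇐ 1 + 2).** The alcohol comes from aldehyde 3 by hydride reduction. Aldehyde 3 is cut at two ring bonds, C3–C3a and O1–C2, to bromophenol 1 and diene 2. The forward palladium-catalysed heteroannulation closes the five-membered ring and sets ring C2 in one step from two commercial compounds.

## Alternatives that were turned down

**Alternative 1:** the textbook route. Cut the benzylic ester C–O bond and the C2=C1′ double bond.
- Forward key step: Horner–Wadsworth–Emmons olefination of a six-carbon aldehyde with a 2-phosphono-3-methylsuccinate such as A1, then ester adjustment and esterification with 4.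
- Why turned down: the ordinary dialkyl phosphonate gives the E alkylidene succinate A2, with pentyl trans to the C1 carboxyl, which is the wrong geometry. The Z-selective variants are less dependable with an α-branched phosphonate.
- The stereocentre has to be bought stoichiometrically and introduced by displacement. Two orthogonal esters are needed, and the tert-butyl group of A2 cannot be removed without cleaving the p-alkoxybenzyl ester.
- In the classical order the C4 acid is activated next to C3, which invites epimerisation. The sequence runs to eight or nine steps. A Z-selective variant of it is kept only as the fallback for the key step.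

**Alternative 2:** cut only the C4–O acyl bond and keep both carboxyls unprotected.
- Forward key step: alcohol 4 opens the cyclic anhydride A3 at the non-conjugated carbonyl, the regiochemistry known for simple 2-alkylidene succinic anhydrides.
- Why turned down: A3 must itself be made as a single enantiomer with the Z geometry, which is the whole problem again.
- In the anhydride the C3 hydrogen is far more acidic. Heat or a trace of base moves the double bond into the ring to give the achiral maleic anhydride A4, which destroys both stereo elements.
- The methyl group on C3 hinders exactly the carbonyl that has to react.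

**Alternative 3:** form the C3–H bond last, with an enzyme.
- Forward key step: an ene-reductase (Old Yellow Enzyme family) reduces the 3-methylidene compound A5, adding hydride to the terminal CH2 and a proton to C3, and choosing one of three C=C bonds.
- A5 would come from 9 by palladium-catalysed hydrostannation to stannane A6 and Stille coupling with the 2-bromoacrylate A7 of alcohol 4.
- Why turned down: the substrate is a large lipophilic benzylic ester, far from the small acrylate and itaconate esters these enzymes are known to accept. The facial preference cannot be predicted and would have to be found by screening.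
- The cross-conjugated diene offers the hydride a second position, C1′, which would cost the Z alkene.
- The route needs stoichiometric tin and two more steps than the chosen one.

Key step: step 5

Assumption: the bond symbols of the SMILES place C3 and the pentyl chain on opposite sides of C2=C1′ (2Z), and this isomer is taken as the target; compounds 1, 2, 5, 7 and 8 are commercial.

## Route

Step 1
Reactants: 1 3-bromo-4-hydroxybenzaldehyde; 2 isoprene (2-methylbuta-1,3-diene)
Product: 3 (2S)-2-(prop-1-en-2-yl)-2,3-dihydro-1-benzofuran-5-carbaldehyde
Conditions: Pd2(dba)3·CHCl3 (2.5 mol%), chiral sulfinamide–monophosphine ligand of the TY-Phos type (10 mol%, enantiomer that gives 2S), K3PO4 (2 equiv), 2 (3 equiv), toluene, 80 °C, sealed tube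
Reagents that add atoms: none
Why: Enantioselective Heck/Tsuji–Trost heteroannulation (Larock-type) of an o-bromophenol with a 1,3-diene, a reaction class with close precedent for isoprene: the aryl group adds to the unsubstituted end of the monosubstituted vinyl group of 2, and the phenoxide attacks the internal terminus of the resulting η3-allyl palladium complex in a 5-exo closure. The chiral phosphine on palladium sets ring C2; the aldehyde is inert to these conditions.

Step 2
Reactants: 3 (2S)-2-(prop-1-en-2-yl)-2,3-dihydro-1-benzofuran-5-carbaldehyde
Product: 4 [(2S)-2-(prop-1-en-2-yl)-2,3-dihydro-1-benzofuran-5-yl]methanol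
Conditions: NaBH4 (0.5 equiv), MeOH, 0 °C
Reagents that add atoms: none
Why: Chemoselective borohydride reduction of the aryl aldehyde; the isopropenyl group and the ring stereocentre are not touched.

Step 3
Reactants: 4 [(2S)-2-(prop-1-en-2-yl)-2,3-dihydro-1-benzofuran-5-yl]methanol; 5 2-bromopropanoic acid (racemic)
Product: 6 [(2S)-2-(prop-1-en-2-yl)-2,3-dihydro-1-benzofuran-5-yl]methyl (2RS)-2-bromopropanoate (both epimers at the C–Br carbon)
Conditions: DCC (1.1 equiv), DMAP (5 mol%), CH2Cl2, −10 → 0 °C
Reagents that add atoms: none
Why: Steglich esterification under neutral conditions, which avoids the hydrogen halide that would ionise the p-alkoxybenzyl alcohol. The racemic acid is used on purpose, because step 5 erases the configuration at the C–Br carbon.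

Step 4
Reactants: 7 oct-2-ynoic acid; 8 2-(trimethylsilyl)ethan-1-ol
Product: 9 2-(trimethylsilyl)ethyl oct-2-ynoate
Conditions: DCC (1.1 equiv), DMAP (5 mol%), CH2Cl2, 0 °C → rt
Reagents that add atoms: none
Why: Steglich esterification; the silylethyl ester is chosen because it should survive silane and phosphate and is later removed by fluoride, without acid or hydrogen.

Step 5
Reactants: 6 [(2S)-2-(prop-1-en-2-yl)-2,3-dihydro-1-benzofuran-5-yl]methyl (2RS)-2-bromopropanoate; 9 2-(trimethylsilyl)ethyl oct-2-ynoate
Product: 10 4-{[(2S)-2-(prop-1-en-2-yl)-2,3-dihydro-1-benzofuran-5-yl]methyl} 1-[2-(trimethylsilyl)ethyl] (2Z,3R)-2-hexylidene-3-methylbutanedioate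
Conditions: NiBr2·(MeOCH2CH2OMe) (10 mol%), (4S,4′S)- or (4R,4′R)-2,2′-(propane-2,2-diyl)bis(4-phenyl-4,5-dihydro-1,3-oxazole) (12 mol%, the antipode that gives 3R, assigned in a pilot run), (EtO)3SiH (2 equiv, slow addition), K3PO4·H2O (2 equiv), 9 (1.5 equiv), N,N-dimethylacetamide, 0 °C → rt
Reagents that add atoms: none
Why: Proposed new method: a ligated nickel hydride, formed from the divalent nickel salt, the silane and phosphate, should add syn across the triple bond of 9 with hydride going to the β-carbon (C1′) and nickel to the ester-bearing carbon (C2), the polarity imposed by the conjugated ester and the regiochemistry seen in palladium-catalysed hydrostannation of 2-ynoates and in nickel-hydride α-hydroalkylation of acrylamides. Monovalent nickel abstracts bromine from either epimer of 6 to give one planar, ester-stabilised C3 radical, which is captured by the alkenylnickel species; reductive elimination from trivalent nickel then forms the C2–C3 bond with retention at the alkenyl carbon. The closest known reaction types are nickel-hydride hydroalkylation of alkynes with alkyl halides and nickel-catalysed enantioconvergent coupling of racemic α-halo carbonyl compounds with olefins under hydride conditions; the combination of an α-bromo ester with a 2-ynoate has not been shown. No ring is closed. The C3 stereocentre is controlled by the chiral bis(oxazoline) on nickel in the radical capture and reductive elimination, so both C–Br epimers should converge on 3R and the remote ring stereocentre plays no part. The 2Z geometry follows from syn hydrometalation: the C1′ hydrogen and nickel, and therefore the hydrogen and C3, end up cis, with pentyl cis to the silylethyl ester; if the alkenylnickel equilibrates through an oxygen-bound allenolate, nickel still prefers the position anti to pentyl, which leads to the same isomer. The step needs hydride insertion into the activated alkyne of 9 and not into the 1,1-disubstituted isopropenyl group of 6, coupling in preference to hydrodebromination of 6 (excess 9, slow silane addition), and no addition of the electrophilic C3 radical to the electron-poor ynoate, which the polarity mismatch should secure.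

Step 6
Reactants: 10 4-{[(2S)-2-(prop-1-en-2-yl)-2,3-dihydro-1-benzofuran-5-yl]methyl} 1-[2-(trimethylsilyl)ethyl] (2Z,3R)-2-hexylidene-3-methylbutanedioate
Product: 12 (2Z,3R)-2-hexylidene-3-methyl-4-oxo-4-{[(2S)-2-(prop-1-en-2-yl)-2,3-dihydro-1-benzofuran-5-yl]methoxy}butanoic acid (target), via tetrabutylammonium carboxylate 11 (not isolated)
Conditions: TBAF (1 M in THF, 2 equiv), THF, 0 °C; then AcOH (2 equiv), pH 5 phosphate buffer work-up
Reagents that add atoms: none
Why: Fluoride attacks silicon and a Peterson-type β-fragmentation releases ethene and the C1 carboxylate, which acetic acid protonates. The p-alkoxybenzyl ester, the isopropenyl group and the Z alkene should not react, and short exposure at 0 °C should keep C3 from epimerising.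

## Compound list

1 | 3-bromo-4-hydroxybenzaldehyde | O=Cc1ccc(O)c(Br)c1 | starting material
2 | isoprene (2-methylbuta-1,3-diene) | C=CC(C)=C | starting material
3 | (2S)-2-(prop-1-en-2-yl)-2,3-dihydro-1-benzofuran-5-carbaldehyde | C=C(C)[C@@H]1Cc2cc(C=O)ccc2O1 | intermediate
4 | [(2S)-2-(prop-1-en-2-yl)-2,3-dihydro-1-benzofuran-5-yl]methanol | C=C(C)[C@@H]1Cc2cc(CO)ccc2O1 | intermediate
5 | 2-bromopropanoic acid (racemic) | CC(Br)C(=O)O | starting material
6 | [(2S)-2-(prop-1-en-2-yl)-2,3-dihydro-1-benzofuran-5-yl]methyl (2RS)-2-bromopropanoate | C=C(C)[C@@H]1Cc2cc(COC(=O)C(C)Br)ccc2O1 | intermediate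
7 | oct-2-ynoic acid | CCCCCC#CC(=O)O | starting material
8 | 2-(trimethylsilyl)ethan-1-ol | C[Si](C)(C)CCO | starting material
9 | 2-(trimethylsilyl)ethyl oct-2-ynoate | CCCCCC#CC(=O)OCC[Si](C)(C)C | intermediate
10 | 4-{[(2S)-2-(prop-1-en-2-yl)-2,3-dihydro-1-benzofuran-5-yl]methyl} 1-[2-(trimethylsilyl)ethyl] (2Z,3R)-2-hexylidene-3-methylbutanedioate | C=C(C)[C@@H]1Cc2cc(COC(=O)[C@H](C)/C(=C/CCCCC)C(=O)OCC[Si](C)(C)C)ccc2O1 | intermediate
11 | tetrabutylammonium (2Z,3R)-2-hexylidene-3-methyl-4-oxo-4-{[(2S)-2-(prop-1-en-2-yl)-2,3-dihydro-1-benzofuran-5-yl]methoxy}butanoate | C=C(C)[C@@H]1Cc2cc(COC(=O)[C@H](C)/C(=C/CCCCC)C(=O)[O-])ccc2O1.CCCC[N+](CCCC)(CCCC)CCCC | intermediate (not isolated)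
12 | (2Z,3R)-2-hexylidene-3-methyl-4-oxo-4-{[(2S)-2-(prop-1-en-2-yl)-2,3-dihydro-1-benzofuran-5-yl]methoxy}butanoic acid | C=C(C)[C@@H]1Cc2cc(COC(=O)[C@H](C)/C(=C/CCCCC)C(=O)O)ccc2O1 | target

## Step count and risk

Total step count: 6. Longest linear sequence: 5 steps (steps 1, 2, 3, 5, 6); step 4 is a one-step side branch.

**Step 5 (key step, proposed new method).**
- What may go wrong:
  - The nickel hydride may reduce the partners separately, by hydrodebromination of 6 or semi-reduction of 9, because the cross-coupling has to outrun both.
  - Facial discrimination of the C3 radical may be poor, because a plain benzylic ester gives the ligand less to hold than the amides for which such couplings are established.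
  - The ester-stabilised radical may add to the electron-rich isopropenyl group, or the hydride may insert there.
  - The alkene geometry may leak if the alkenylnickel species equilibrates before coupling.
  - Phosphate may slowly epimerise C3 in the product.
- Fallback (known chemistry throughout; sets out from 4 and 8, comes back at 10):
  - Alcohol 4 is esterified with commercial (2R)-2-bromopropanoic acid (DCC, DMAP cat., CH2Cl2, −10 °C) to give [(2S)-2-(prop-1-en-2-yl)-2,3-dihydro-1-benzofuran-5-yl]methyl (2R)-2-bromopropanoate F1.
  - Alcohol 8 is esterified with commercial [bis(2,2,2-trifluoroethoxy)phosphoryl]acetic acid (DCC, DMAP cat.) to give 2-(trimethylsilyl)ethyl [bis(2,2,2-trifluoroethoxy)phosphoryl]acetate F2.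
  - The sodium salt of F2 (NaH, THF/DMF, 0 °C → rt) displaces the bromide of F1 with inversion to give the phosphonosuccinate 4-{[(2S)-2-(prop-1-en-2-yl)-2,3-dihydro-1-benzofuran-5-yl]methyl} 1-[2-(trimethylsilyl)ethyl] (3S)-2-[bis(2,2,2-trifluoroethoxy)phosphoryl]-3-methylbutanedioate F3, as a mixture at C2, which does not matter.
  - A Still–Gennari olefination of hexanal with F3 (KHMDS, 18-crown-6, THF, −78 °C) should close C2=C1′ with the pentyl chain cis to the silylethyl ester and give 10.
  - Here C3 comes from the chiral pool and no radical or hydride meets the isopropenyl group, at the price of three more operations.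

**Step 6.**
- What may go wrong: the basicity of fluoride may cause epimerisation at C3, or migration of the double bond into the C2–C3 position, before the ester has fragmented.
- Fallback (sets out from 7, comes back at 12): the fluoride-triggered β-fragmentation is replaced by O–Si cleavage under buffered, weakly acidic conditions.
  - Acid 7 is silylated (chlorotri(propan-2-yl)silane, imidazole, CH2Cl2) to tri(propan-2-yl)silyl oct-2-ynoate F4.
  - F4 is coupled with 6 under the conditions of step 5 to give 4-{[(2S)-2-(prop-1-en-2-yl)-2,3-dihydro-1-benzofuran-5-yl]methyl} 1-[tri(propan-2-yl)silyl] (2Z,3R)-2-hexylidene-3-methylbutanedioate F5.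
  - The silyl ester is cleaved with HF·pyridine buffered with pyridine (THF, 0 °C) to give 12 directly.

**Step 1.**
- What may go wrong: enantioselection may be incomplete with the electron-poor, formyl-substituted phenoxide. Insertion at the other diene terminus, or β-hydride elimination to an open Heck diene, may compete with ring closure.
- Fallback (sets out from 1 and 2, comes back at 3): stereocontrol by catalyst is given up for a resolution.
  - The annulation is run with an achiral catalyst (Pd(OAc)2, triarylphosphine, Na2CO3, DMF, 100 °C) to give racemic 2-(prop-1-en-2-yl)-2,3-dihydro-1-benzofuran-5-carbaldehyde F6.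
  - The enantiomers are separated by preparative chromatography on a cellulose-carbamate chiral stationary phase; the 2S enantiomer is 3.

## Further compounds

F1 | step 5 | [(2S)-2-(prop-1-en-2-yl)-2,3-dihydro-1-benzofuran-5-yl]methyl (2R)-2-bromopropanoate | C=C(C)[C@@H]1Cc2cc(COC(=O)[C@@H](C)Br)ccc2O1
F2 | step 5 | 2-(trimethylsilyl)ethyl [bis(2,2,2-trifluoroethoxy)phosphoryl]acetate | C[Si](C)(C)CCOC(=O)CP(=O)(OCC(F)(F)F)OCC(F)(F)F
F3 | step 5 | 4-{[(2S)-2-(prop-1-en-2-yl)-2,3-dihydro-1-benzofuran-5-yl]methyl} 1-[2-(trimethylsilyl)ethyl] (3S)-2-[bis(2,2,2-trifluoroethoxy)phosphoryl]-3-methylbutanedioate | C=C(C)[C@@H]1Cc2cc(COC(=O)[C@H](C)C(P(=O)(OCC(F)(F)F)OCC(F)(F)F)C(=O)OCC[Si](C)(C)C)ccc2O1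
F4 | step 6 | tri(propan-2-yl)silyl oct-2-ynoate | CCCCCC#CC(=O)O[Si](C(C)C)(C(C)C)C(C)C
F5 | step 6 | 4-{[(2S)-2-(prop-1-en-2-yl)-2,3-dihydro-1-benzofuran-5-yl]methyl} 1-[tri(propan-2-yl)silyl] (2Z,3R)-2-hexylidene-3-methylbutanedioate | C=C(C)[C@@H]1Cc2cc(COC(=O)[C@H](C)/C(=C/CCCCC)C(=O)O[Si](C(C)C)(C(C)C)C(C)C)ccc2O1
F6 | step 1 | racemic 2-(prop-1-en-2-yl)-2,3-dihydro-1-benzofuran-5-carbaldehyde | C=C(C)C1Cc2cc(C=O)ccc2O1
A1 | alternative 1 | 1-tert-butyl 4-methyl (3S)-2-(diethoxyphosphoryl)-3-methylbutanedioate | COC(=O)[C@H](C)C(P(=O)(OCC)OCC)C(=O)OC(C)(C)C
A2 | alternative 1 | 1-tert-butyl 4-methyl (2E,3R)-2-hexylidene-3-methylbutanedioate | COC(=O)[C@H](C)/C(=C\CCCCC)C(=O)OC(C)(C)C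
A3 | alternative 2 | (3Z,4R)-3-hexylidene-4-methyloxolane-2,5-dione | O=C1[C@H](C)/C(=C/CCCCC)C(=O)O1
A4 | alternative 2 | 3-hexyl-4-methylfuran-2,5-dione | CCCCCCC1=C(C)C(=O)OC1=O
A5 | alternative 3 | 4-{[(2S)-2-(prop-1-en-2-yl)-2,3-dihydro-1-benzofuran-5-yl]methyl} 1-[2-(trimethylsilyl)ethyl] (2Z)-2-hexylidene-3-methylidenebutanedioate | C=C(C)[C@@H]1Cc2cc(COC(=O)C(=C)/C(=C/CCCCC)C(=O)OCC[Si](C)(C)C)ccc2O1
A6 | alternative 3 | 2-(trimethylsilyl)ethyl (2E)-2-(tributylstannyl)oct-2-enoate | CCCCC/C=C(/[Sn](CCCC)(CCCC)CCCC)C(=O)OCC[Si](C)(C)C
A7 | alternative 3 | [(2S)-2-(prop-1-en-2-yl)-2,3-dihydro-1-benzofuran-5-yl]methyl 2-bromoprop-2-enoate | C=C(C)[C@@H]1Cc2cc(COC(=O)C(Br)=C)ccc2O1
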